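## Retrosynthetic overview

- The target, the stearate of 3-(3,4-dihydroxy-5-methoxyphenyl)propan-1-ol, is cut between ring carbon C1 and the benzylic CH2. The ring is taken as 3-methoxy-1,2-benzoquinone (the catechol one oxidation level up) and the chain as a 3-(stearoyloxy)propyl radical delivered from boron.
- Enabling feature: the adjacent hydroxyl-bearing ring carbons C3 and C4 can be raised to a 1,2-dione. Ring carbon C1 then becomes the unsubstituted β-carbon of the C3=O/C2=C1 enone, while the lone pair of the methoxy oxygen on C5 enriches C6 and C2 and so steers attack to C1. Conjugate addition and enolisation return the benzene ring with both hydroxyls free, so no protecting group is needed.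
- The radical precursor is the B-alkylcatecholborane from anti-Markovnikov hydroboration of allyl stearate (stearic acid plus allyl alcohol), so the ester is in place before the coupling.
- Ring order: no ring is built. The purchased benzene ring of 3-methoxycatechol is dearomatised by oxidation and re-aromatised in the key step.

Key step: step 4

Remark: the target has no stereocentre; the only stereocentre that appears on the way (in a transient dienolate of the key step) is erased on aromatisation.

## Route

Step 1
Reactants: 1 allyl alcohol (prop-2-en-1-ol); 2 stearic acid (octadecanoic acid)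
Product: 3 allyl stearate (prop-2-en-1-yl octadecanoate)
Conditions: 1 (3 equiv), TsOH·H2O (5 mol%), toluene, reflux, Dean–Stark trap
Reagents that add atoms: none
Why: Fischer esterification of an unhindered primary alcohol with a fatty acid, driven to completion by azeotropic removal of water.

Step 2
Reactants: 4 3-methoxycatechol (3-methoxybenzene-1,2-diol)
Product: 5 3-methoxy-1,2-benzoquinone (3-methoxycyclohexa-3,5-diene-1,2-dione)
Conditions: o-chloranil (3,4,5,6-tetrachloro-1,2-benzoquinone, 1.0 equiv), Et2O, −20 °C, dark; cold filtration, used the same day
Reagents that add atoms: none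
Why: Catechol-to-quinone redox exchange with the higher-potential o-chloranil under cold, anhydrous, non-nucleophilic conditions, from which the o-quinone should crystallise while tetrachlorocatechol stays in the ether.

Step 3
Reactants: 3 allyl stearate
Product: 6 3-(1,3,2-benzodioxaborol-2-yl)propyl octadecanoate
Conditions: catecholborane (0.9 equiv relative to 3), N,N-dimethylacetamide (10 mol%), CH2Cl2, reflux, Ar; volatiles removed, crude 6 used directly
Reagents that add atoms: catecholborane (1,3,2-benzodioxaborole), [H]B1Oc2ccccc2O1
Why: Amide-catalysed anti-Markovnikov hydroboration of a terminal alkene with catecholborane, which places boron on the unhindered terminal carbon and leaves the ester untouched, the slight excess of alkene consuming all B–H so that no hydride meets the quinone later.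

Step 4
Reactants: 5 3-methoxy-1,2-benzoquinone; 6 3-(1,3,2-benzodioxaborol-2-yl)propyl octadecanoate
Product: 9 3-(3,4-dihydroxy-5-methoxyphenyl)propyl octadecanoate (target), via boron dienolate 7 (not isolated), via aryl catechol borate 8 (not isolated)
Conditions: 6 (1.5 equiv), CH2Cl2, 0 °C, 5 in CH2Cl2 added over 1 h with slow admission of air (initiator), then rt; degassed aqueous NaH2PO4 (pH 5) work-up
Reagents that add atoms: none
Why: Proposed new method: a radical chain in which the primary 3-(stearoyloxy)propyl radical released from 6 (initiation by traces of O2) adds to C5 of quinone 5, and the resulting α-keto (enoxyl) radical attacks boron of a second molecule of 6 through oxygen (homolytic substitution), giving boron dienolate 7 and a new alkyl radical; 7 aromatises by proton shift to borate 8, which the aqueous work-up hydrolyses to the free catechol. The closest known reaction type is the radical conjugate addition of B-alkylcatecholboranes and of trialkylboranes to 1,4-benzoquinones, which gives 2-alkylhydroquinones; its transfer to a 1,2-benzoquinone is the new element. No ring is closed, and the single new stereocentre (the sp3 ring carbon of 7) is uncontrolled and vanishes on aromatisation. The step needs attack at carbon rather than at carbonyl oxygen, and at C5 rather than C4 or C6: a nucleophilic primary alkyl radical should prefer the carbon of an unhindered quinone, C5 is the unsubstituted β-carbon of the C1 carbonyl, and the methoxy oxygen on C3 donates into C4 and C6 and deactivates them, which is also why polar Michael donors add to this quinone at C5. Holding the product as borate 8 until work-up and adding 5 slowly to an excess of 6 should suppress redox exchange between product catechol and unreacted quinone and the self-condensation of 5.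

## Compound list

1 | allyl alcohol (prop-2-en-1-ol) | C=CCO | starting material
2 | stearic acid (octadecanoic acid) | CCCCCCCCCCCCCCCCCC(=O)O | starting material
3 | allyl stearate (prop-2-en-1-yl octadecanoate) | CCCCCCCCCCCCCCCCCC(=O)OCC=C | intermediate
4 | 3-methoxycatechol (3-methoxybenzene-1,2-diol) | COc1cccc(O)c1O | starting material
5 | 3-methoxy-1,2-benzoquinone (3-methoxycyclohexa-3,5-diene-1,2-dione) | COC1=CC=CC(=O)C1=O | intermediate
6 | 3-(1,3,2-benzodioxaborol-2-yl)propyl octadecanoate | CCCCCCCCCCCCCCCCCC(=O)OCCCB1Oc2ccccc2O1 | intermediate
7 | 3-[3-(1,3,2-benzodioxaborol-2-yloxy)-5-methoxy-4-oxocyclohexa-2,5-dien-1-yl]propyl octadecanoate (boron dienolate, racemic) | CCCCCCCCCCCCCCCCCC(=O)OCCCC1C=C(OB2Oc3ccccc3O2)C(=O)C(OC)=C1 | intermediate (not isolated)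
8 | 3-[3-(1,3,2-benzodioxaborol-2-yloxy)-4-hydroxy-5-methoxyphenyl]propyl octadecanoate (aryl catechol borate) | CCCCCCCCCCCCCCCCCC(=O)OCCCc1cc(OB2Oc3ccccc3O2)c(O)c(OC)c1 | intermediate (not isolated)
9 | 3-(3,4-dihydroxy-5-methoxyphenyl)propyl octadecanoate | CCCCCCCCCCCCCCCCCC(=O)OCCCc1cc(O)c(O)c(OC)c1 | target

## Step count and risks

Total step count: 4. Longest linear sequence: 3 steps (steps 1, 3 and 4); step 2 is a one-step side branch.

Steps most likely to fail:

1. Step 4 (proposed new method). The alkyl radical may add to a carbonyl oxygen and give catechol monoethers, or to C4 or C6; the chain may be outrun by self-condensation of the quinone; the product may be drained by redox exchange with unreacted quinone. Fallback with known chemistry, setting out from allyl stearate 3 and coming back at target 9: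
   - Commercial 5-bromo-2-hydroxy-3-methoxybenzaldehyde would be converted by Dakin oxidation (H2O2, aqueous NaOH, then acid) into 5-bromo-3-methoxybenzene-1,2-diol F1, whose bromine sits para to the central hydroxyl.
   - Benzylation (BnBr, K2CO3, DMF) would give 1,2-bis(benzyloxy)-5-bromo-3-methoxybenzene F2.
   - Hydroboration of 3 with 9-BBN (THF, 0 °C to rt) would give 3-(9-borabicyclo[3.3.1]nonan-9-yl)propyl octadecanoate F3.
   - B-alkyl Suzuki–Miyaura coupling of F3 with F2 (PdCl2(dppf), K3PO4, DMF/THF/H2O, 50 °C) would form the same aryl–CH2 bond in 3-[3,4-bis(benzyloxy)-5-methoxyphenyl]propyl octadecanoate F4.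
   - Hydrogenolysis (H2, Pd/C, EtOAc) would release 9.

2. Step 2. The o-quinone may decompose or dimerise during isolation, or be over-oxidised, so that no clean quinone reaches the key step. Fallback that gives up the quinone logic, setting out from allyl alcohol 1 and coming back at target 9:
   - Mitsunobu etherification of commercial 2-hydroxy-3-methoxybenzaldehyde with 1 (PPh3, DIAD, THF) would give 2-(allyloxy)-3-methoxybenzaldehyde F5.
   - Baeyer–Villiger oxidation (mCPBA, CH2Cl2) would give 2-(allyloxy)-3-methoxyphenyl formate F6, cleaved in the same flask (KOH, MeOH/H2O) to 2-(allyloxy)-3-methoxyphenol F7.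
   - Thermal para-Claisen rearrangement (N,N-diethylaniline, 190 °C) would give 5-allyl-3-methoxybenzene-1,2-diol F8. Both ortho positions of the allyloxy oxygen are blocked, so the allyl group travels by a Claisen and then a Cope shift to the para carbon.
   - Hydroboration–oxidation (9-BBN, THF; NaBO3·4H2O, H2O) would give 5-(3-hydroxypropyl)-3-methoxybenzene-1,2-diol F9.
   - Lipase-catalysed esterification with stearic acid 2 (immobilised Candida antarctica lipase B, 2-methylbutan-2-ol, molecular sieves, 50 °C), selective for the primary alcohol over the phenols, would give 9.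

3. Step 3. Boron may be placed on the internal carbon of the allylic ester, followed by β-elimination of the acyloxy group, or the hydroboration may stall and leave B–H that would reduce the quinone. Fallback setting out from allyl stearate 3 and coming back at boronate 6:
   - Hydroboration with pinacolborane catalysed by [Ir(cod)Cl]2 and bis(diphenylphosphino)methane (CH2Cl2, rt), which is terminal-selective, would give 3-(4,4,5,5-tetramethyl-1,3,2-dioxaborolan-2-yl)propyl octadecanoate F10.
   - Transesterification with excess methylboronic acid (acetone, dilute aqueous HCl, rt; the volatile pinacol ester evaporated) would give [3-(octadecanoyloxy)propyl]boronic acid F11.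
   - Condensation with catechol (toluene, azeotropic removal of water) would give 6.

Further compounds
F1 | step 4 | 5-bromo-3-methoxybenzene-1,2-diol | COc1cc(Br)cc(O)c1O
F2 | step 4 | 1,2-bis(benzyloxy)-5-bromo-3-methoxybenzene | COc1cc(Br)cc(OCc2ccccc2)c1OCc1ccccc1
F3 | step 4 | 3-(9-borabicyclo[3.3.1]nonan-9-yl)propyl octadecanoate | CCCCCCCCCCCCCCCCCC(=O)OCCCB1C2CCCC1CCC2
F4 | step 4 | 3-[3,4-bis(benzyloxy)-5-methoxyphenyl]propyl octadecanoate | CCCCCCCCCCCCCCCCCC(=O)OCCCc1cc(OC)c(OCc2ccccc2)c(OCc2ccccc2)c1
F5 | step 2 | 2-(allyloxy)-3-methoxybenzaldehyde | COc1cccc(C=O)c1OCC=C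
F6 | step 2 | 2-(allyloxy)-3-methoxyphenyl formate | COc1cccc(OC=O)c1OCC=C
F7 | step 2 | 2-(allyloxy)-3-methoxyphenol | COc1cccc(O)c1OCC=C
F8 | step 2 | 5-allyl-3-methoxybenzene-1,2-diol | COc1cc(CC=C)cc(O)c1O
F9 | step 2 | 5-(3-hydroxypropyl)-3-methoxybenzene-1,2-diol | COc1cc(CCCO)cc(O)c1O
F10 | step 3 | 3-(4,4,5,5-tetramethyl-1,3,2-dioxaborolan-2-yl)propyl octadecanoate | CCCCCCCCCCCCCCCCCC(=O)OCCCB1OC(C)(C)C(C)(C)O1
F11 | step 3 | [3-(octadecanoyloxy)propyl]boronic acid | CCCCCCCCCCCCCCCCCC(=O)OCCCB(O)O
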